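**Retrosynthetic overview**

1. Target ⇒ C8 alcohol of the germacranolide core + (2R,3R)-epoxyangelic acid (Yamaguchi esterification, last step). The oxirane arrives ready-made from a Sharpless epoxidation of angelyl alcohol.
2. α-Methylene-γ-lactone ⇒ 6,12-diol (oxidative lactonisation). Ten-membered carbocycle ⇒ open chain by Nozaki–Hiyama–Kishi closure of C5–C6 ((E)-alkenyl iodide + C6 aldehyde).
3. Key fragment union at C9–C10: chelation-controlled addition of the eight-carbon west fragment, a (Z)-alkenylmagnesium (C10, C14, C1–C5, C15; C5 masked as alkenylstannane), to the seven-carbon east fragment, an α-PMB-oxy aldehyde (C6–C9, C11–C13), with acetylation in the same flask.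
4. East fragment ⇒ Sharpless epoxide of (E)-but-2-ene-1,4-diol mono-PMB ether + 2-(silyloxymethyl)vinyl Grignard reagent (C2-selective opening sets C7/C8). West fragment ⇒ pent-4-yn-1-ol (Negishi carboalumination) + iodoethane (Stork–Zhao (Z)-iodo-olefination).
5. Ring order: carbocycle (step 19), then lactone (step 21); the oxirane is never formed on the core.

Assumption: the target is taken exactly as the SMILES draws it (6S,7R,8R,9R; 1(10)Z,4E; (2R,3R)-epoxyangelate). Germacrane locants are used in the explanations and in the names of the macrocycles (C1–C10 ring, C11–C13 lactone carbons, C14 on C10, C15 on C4, lactone oxygen on C6); open-chain systematic names carry their own locants.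

**Route**

Step 1
Reactants: 1 2,3-dibromoprop-1-ene
Product: 2 2-bromoprop-2-en-1-ol
Conditions: K2CO3 (1.1 equiv), H2O, 100 °C
Reagents that add atoms: water (O)
Why: SN2 hydrolysis of the allylic C–Br bond only; the vinylic bromide does not substitute.

Step 2
Reactants: 2 2-bromoprop-2-en-1-ol
Product: 3 [(2-bromoprop-2-en-1-yl)oxy](tert-butyl)diphenylsilane
Conditions: TBDPSCl, imidazole, DMF, 0 °C → rt
Reagents that add atoms: tert-butyl(chloro)diphenylsilane (CC(C)(C)[Si](Cl)(c1ccccc1)c1ccccc1)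
Why: Imidazole-promoted silylation of the only hydroxyl group gives the robust ether that later masks C12–OH.

Step 3
Reactants: 4 (2E)-but-2-ene-1,4-diol
Product: 5 (2E)-4-[(4-methoxyphenyl)methoxy]but-2-en-1-ol
Conditions: 4 (3 equiv), NaH (1 equiv), THF/DMF, 0 °C; PMBCl (1 equiv), Bu4NI (cat.), 0 °C → rt
Reagents that add atoms: 4-methoxybenzyl chloride (COc1ccc(CCl)cc1)
Why: Williamson ether synthesis; the threefold excess of the symmetric diol makes the mono-ether the main product.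

Step 4
Reactants: 5 (2E)-4-[(4-methoxyphenyl)methoxy]but-2-en-1-ol
Product: 6 [(2S,3S)-3-{[(4-methoxyphenyl)methoxy]methyl}oxiran-2-yl]methanol
Conditions: Ti(OiPr)4 (0.1 equiv), L-(+)-diethyl tartrate (0.12 equiv), t-BuOOH (2 equiv), 4 Å MS, CH2Cl2, −20 °C
Reagents that add atoms: tert-butyl hydroperoxide (CC(C)(C)OO)
Why: Katsuki–Sharpless asymmetric epoxidation; with L-(+)-tartrate the (E)-allylic alcohol gives the (2S,3S)-epoxide, which fixes the future C7 and C8.

Step 5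
Reactants: 6 the (2S,3S)-epoxy alcohol; 3 the 2-bromoallyl TBDPS ether
Product: 8 (2R,3R)-2-{3-[(tert-butyldiphenylsilyl)oxy]prop-1-en-2-yl}-4-[(4-methoxyphenyl)methoxy]butane-1,3-diol, via alkenylmagnesium bromide 7 (not isolated)
Conditions: 3 (3 equiv), Mg turnings, THF, 40 °C; CuI (0.3 equiv), −30 °C; 6, −30 → 0 °C
Reagents that add atoms: none
Why: Copper-catalysed Grignard opening of a 2,3-epoxy alcohol by SN2 attack with inversion at C2 (future C7), favoured over C3 by the electron-withdrawing CH2OPMB group and the magnesium alkoxide, gives the anti C7/C8 pair.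

Step 6
Reactants: 8 the (2R,3R)-1,3-diol
Product: 9 (2R,3R)-4-[(tert-butyldimethylsilyl)oxy]-3-{3-[(tert-butyldiphenylsilyl)oxy]prop-1-en-2-yl}-1-[(4-methoxyphenyl)methoxy]butan-2-ol
Conditions: TBSCl (1.05 equiv), imidazole, CH2Cl2, −10 °C
Reagents that add atoms: tert-butyl(chloro)dimethylsilane (CC(C)(C)[Si](C)(C)Cl)
Why: Silylation is much faster at the primary (C6) hydroxyl than at the hindered secondary (C8) one.

Step 7
Reactants: 9 the C6-TBS ether with free C8–OH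
Product: 10 (4R)-4-[(2R)-1-[(tert-butyldimethylsilyl)oxy]-3-{[(tert-butyldiphenylsilyl)oxy]methyl}but-3-en-2-yl]-2-(4-methoxyphenyl)-1,3-dioxolane (both acetal epimers)
Conditions: DDQ (1.3 equiv), 4 Å MS, CH2Cl2, −10 → 0 °C
Reagents that add atoms: none
Why: Oxidative acetalisation: DDQ oxidises the PMB ether to an oxocarbenium ion that the neighbouring C8 hydroxyl traps as a five-membered 4-methoxybenzylidene acetal.

Step 8
Reactants: 10 the 4-methoxybenzylidene acetal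
Product: 11 (2R,3R)-4-[(tert-butyldimethylsilyl)oxy]-3-{3-[(tert-butyldiphenylsilyl)oxy]prop-1-en-2-yl}-2-[(4-methoxyphenyl)methoxy]butan-1-ol
Conditions: i-Bu2AlH (3 equiv), CH2Cl2, −78 → −20 °C
Reagents that add atoms: none
Why: Regioselective reductive acetal opening; aluminium binds the less hindered primary oxygen, so the PMB ether stays on the secondary C8 oxygen and C9–OH is freed.

Step 9
Reactants: 11 the primary alcohol (C9–OH)
Product: 12 (2R,3R)-4-[(tert-butyldimethylsilyl)oxy]-3-{3-[(tert-butyldiphenylsilyl)oxy]prop-1-en-2-yl}-2-[(4-methoxyphenyl)methoxy]butanal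
Conditions: Dess–Martin periodinane (1.5 equiv), NaHCO3, CH2Cl2, 0 °C → rt; used crude
Reagents that add atoms: none
Why: Buffered Dess–Martin oxidation stops at the α-alkoxy aldehyde without epimerising C8.

Step 10
Reactants: 13 pent-4-yn-1-ol
Product: 15 (4E)-5-iodo-4-methylpent-4-en-1-ol, via alkenylalane 14 (not isolated)
Conditions: AlMe3 (3 equiv), Cp2ZrCl2 (0.25 equiv), CH2Cl2, 0 °C → rt; I2 (1.2 equiv), THF, −30 → 0 °C
Reagents that add atoms: trimethylaluminium (C[Al](C)C); iodine (II)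
Why: Negishi zirconium-catalysed carboalumination adds Me–Al syn across the alkyne with aluminium at the terminus, and iodinolysis with retention gives the (E)-iodide.

Step 11
Reactants: 15 (4E)-5-iodo-4-methylpent-4-en-1-ol
Product: 16 (4E)-4-methyl-5-(tributylstannyl)pent-4-en-1-ol
Conditions: Bu3SnSnBu3 (2 equiv), Pd(PPh3)4 (5 mol %), toluene, 90 °C
Reagents that add atoms: hexabutyldistannane (CCCC[Sn](CCCC)(CCCC)[Sn](CCCC)(CCCC)CCCC)
Why: Palladium-catalysed stannylation of the alkenyl iodide (oxidative addition, tin transfer, reductive elimination) keeps the (E) geometry and gives a masked iodide that survives t-BuLi.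

Step 12
Reactants: 16 the stannyl alcohol
Product: 17 (4E)-4-methyl-5-(tributylstannyl)pent-4-enal
Conditions: Dess–Martin periodinane, NaHCO3, CH2Cl2, 0 °C
Reagents that add atoms: none
Why: Buffered Dess–Martin oxidation gives the aldehyde without protodestannylation.

Step 13
Reactants: 18 iodoethane
Product: 19 ethyl(triphenyl)phosphonium iodide
Conditions: PPh3, toluene, 110 °C
Reagents that add atoms: triphenylphosphine (c1ccc(cc1)P(c1ccccc1)c1ccccc1)
Why: SN2 quaternisation of the phosphine gives the crystalline Wittig salt.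

Step 14
Reactants: 17 the stannyl aldehyde; 19 ethyl(triphenyl)phosphonium iodide
Product: 23 tributyl[(1E,5Z)-6-iodo-2-methylhepta-1,5-dien-1-yl]stannane, via ethylidene ylide 20 (not isolated), via iodoethylphosphonium iodide 21 (not isolated), via iodoethylidene ylide 22 (not isolated)
Conditions: 19 (1.5 equiv), n-BuLi, THF, 0 °C → rt; I2, −78 °C; NaN(SiMe3)2, −78 → −20 °C; 17, −78 °C → rt
Reagents that add atoms: iodine (II)
Why: Stork–Zhao olefination; the α-iodo ylide reacts under kinetic Wittig control to give the (Z)-2-iodoalkene, with iodine cis to the chain as needed for the 1(10)Z olefin.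

Step 15
Reactants: 23 the west fragment (alkenyl iodide/alkenylstannane); 12 the east fragment (α-PMB-oxy aldehyde)
Product: 27 (2R,3R,4R,5Z,9E)-1-[(tert-butyldimethylsilyl)oxy]-2-{3-[(tert-butyldiphenylsilyl)oxy]prop-1-en-2-yl}-3-[(4-methoxyphenyl)methoxy]-5,9-dimethyl-10-(tributylstannyl)deca-5,9-dien-4-yl acetate, via alkenyllithium 24 (not isolated), via alkenylmagnesium bromide 25 (not isolated), via bromomagnesium alkoxide 26 (not isolated)
Conditions: 23 (1.2 equiv), t-BuLi (2.05 equiv per 23), Et2O, −78 °C; MgBr2·OEt2, −78 °C; 12 precomplexed with MgBr2·OEt2 in CH2Cl2, −78 °C; Ac2O (5 equiv), DMAP (0.2 equiv), −78 → 0 °C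
Reagents that add atoms: acetic anhydride (CC(=O)OC(C)=O)
Why: Iodine–lithium exchange with retention, transmetalation to magnesium and Cram-chelate addition (magnesium bridges the aldehyde and α-OPMB oxygens, attack anti to the C7 branch) give the 8,9-syn (9R) alkoxide, which is acetylated in the flask.

Step 16
Reactants: 27 the coupled alkenylstannane
Product: 28 (2R,3R,4R,5Z,9E)-1-[(tert-butyldimethylsilyl)oxy]-2-{3-[(tert-butyldiphenylsilyl)oxy]prop-1-en-2-yl}-10-iodo-3-[(4-methoxyphenyl)methoxy]-5,9-dimethyldeca-5,9-dien-4-yl acetate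
Conditions: I2 (1.1 equiv), CH2Cl2, 0 °C
Reagents that add atoms: iodine (II)
Why: Iododestannylation is an ipso electrophilic substitution that proceeds with retention of the (E) geometry and is far faster than any reaction of iodine with the other alkenes.

Step 17
Reactants: 28 the (E)-alkenyl iodide with C6–OTBS
Product: 29 (2R,3R,4R,5Z,9E)-2-{3-[(tert-butyldiphenylsilyl)oxy]prop-1-en-2-yl}-1-hydroxy-10-iodo-3-[(4-methoxyphenyl)methoxy]-5,9-dimethyldeca-5,9-dien-4-yl acetate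
Conditions: HF·pyridine, pyridine, THF, 0 °C
Reagents that add atoms: none
Why: Under buffered HF the primary TBS ether is cleaved much faster than the TBDPS ether, and the acetate and PMB ether are untouched.

Step 18
Reactants: 29 the primary alcohol (C6–OH)
Product: 30 (2S,3R,4R,5Z,9E)-2-{3-[(tert-butyldiphenylsilyl)oxy]prop-1-en-2-yl}-10-iodo-3-[(4-methoxyphenyl)methoxy]-5,9-dimethyl-1-oxodeca-5,9-dien-4-yl acetate
Conditions: Dess–Martin periodinane, NaHCO3, CH2Cl2, 0 °C; used at once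
Reagents that add atoms: none
Why: Neutral Dess–Martin oxidation gives the β,γ-unsaturated aldehyde without epimerising or conjugating C7 (the descriptor changes only because CHO outranks C8).

Step 19
Reactants: 30 the iodo aldehyde
Product: 32 (6S,7R,8R,9R)-9-acetoxy-12-[(tert-butyldiphenylsilyl)oxy]-8-[(4-methoxybenzyl)oxy]germacra-1(10)Z,4E,11(13)-trien-6-ol, via alkenylchromium dichloride 31 (not isolated)
Conditions: CrCl2 (10 equiv), NiCl2 (0.1 equiv), DMSO/THF (3:1), 0.002 M, slow addition, rt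
Reagents that add atoms: none
Why: Nozaki–Hiyama–Kishi macrocyclisation; the alkenylchromium forms with retention and should add to the aldehyde in the Felkin–Anh sense (anti to the C8 branch, reinforced by 1,3-anti induction from the C8 ether) to give the 6S alcohol.

Step 20
Reactants: 32 the ten-membered allylic alcohol
Product: 33 (6S,7R,8R,9R)-9-acetoxy-8-[(4-methoxybenzyl)oxy]germacra-1(10)Z,4E,11(13)-triene-6,12-diol
Conditions: Bu4NF (1.5 equiv), AcOH (1.5 equiv), THF, 0 °C → rt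
Reagents that add atoms: none
Why: Fluoride desilylation buffered with acetic acid removes the TBDPS ether without hydrolysing or shifting the acetate.

Step 21
Reactants: 33 the 6,12-diol
Product: 36 (6S,7R,8R,9R)-9-acetoxy-8-[(4-methoxybenzyl)oxy]germacra-1(10)Z,4E,11(13)-trien-12,6-olide, via hydroxy enal 34 (not isolated), via lactol 35 (not isolated)
Conditions: TEMPO (0.2 equiv), PhI(OAc)2 (2.5 equiv), CH2Cl2, rt
Reagents that add atoms: none
Why: Oxidative lactonisation; TEMPO oxidises the primary allylic alcohol selectively, the enal is trapped by the C6 hydroxyl as a lactol, and the lactol is oxidised on to the trans-fused α-methylene-γ-lactone.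

Step 22
Reactants: 36 the PMB-protected lactone
Product: 37 (6S,7S,8R,9R)-9-acetoxy-8-hydroxygermacra-1(10)Z,4E,11(13)-trien-12,6-olide
Conditions: DDQ (1.5 equiv), CH2Cl2/pH 7 buffer (10:1), 0 °C → rt
Reagents that add atoms: none
Why: Oxidative PMB cleavage (electron transfer to DDQ, then hydrolysis of the oxocarbenium ion) frees C8–OH under neutral conditions; the C7 descriptor changes by priority only.

Step 23
Reactants: 38 methyl (2Z)-2-methylbut-2-enoate (methyl angelate)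
Product: 39 (2Z)-2-methylbut-2-en-1-ol
Conditions: i-Bu2AlH (2.2 equiv), CH2Cl2, −78 → 0 °C
Reagents that add atoms: none
Why: 1,2-Reduction of the ester at low temperature keeps the (Z) geometry.

Step 24
Reactants: 39 (2Z)-2-methylbut-2-en-1-ol
Product: 40 [(2S,3R)-2,3-dimethyloxiran-2-yl]methanol
Conditions: Ti(OiPr)4 (0.1 equiv), L-(+)-diethyl tartrate (0.12 equiv), t-BuOOH (2 equiv), 4 Å MS, CH2Cl2, −20 °C
Reagents that add atoms: tert-butyl hydroperoxide (CC(C)(C)OO)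
Why: Katsuki–Sharpless asymmetric epoxidation; L-(+)-tartrate gives the (2S,3R)-epoxide, and the cis relation of CH2OH and the C3 methyl follows from the (Z)-alkene.

Step 25
Reactants: 40 the (2S,3R)-epoxy alcohol
Product: 41 (2R,3R)-2,3-dimethyloxirane-2-carboxylic acid
Conditions: TEMPO (0.2 equiv), PhI(OAc)2 (2.2 equiv), MeCN/H2O (1:1), 0 °C → rt
Reagents that add atoms: water (O)
Why: TEMPO-catalysed oxidation through the aldehyde hydrate gives the acid without opening the oxirane; C2 becomes R by priority change only.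

Step 26
Reactants: 41 (2R,3R)-epoxyangelic acid; 37 the C8 alcohol
Product: 43 (3aR,4R,5R,6Z,10E,11aS)-5-(acetyloxy)-6,10-dimethyl-3-methylidene-2-oxo-2,3,3a,4,5,8,9,11a-octahydrocyclodeca[b]furan-4-yl (2R,3R)-2,3-dimethyloxirane-2-carboxylate, via mixed anhydride 42 (not isolated)
Conditions: 41 (2 equiv), 2,4,6-trichlorobenzoyl chloride (2 equiv), Et3N (4 equiv), THF, rt; 37, DMAP (2 equiv), toluene, rt → 40 °C
Reagents that add atoms: none
Why: Yamaguchi esterification; DMAP attacks the mixed anhydride at the epoxy-acyl carbonyl and the acylpyridinium acylates the hindered C8 hydroxyl without touching any stereocentre.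

**Compound list**

1 | 2,3-dibromoprop-1-ene | C=C(Br)CBr | starting material
2 | 2-bromoprop-2-en-1-ol | C=C(Br)CO | intermediate
3 | [(2-bromoprop-2-en-1-yl)oxy](tert-butyl)diphenylsilane | C=C(Br)CO[Si](c1ccccc1)(c1ccccc1)C(C)(C)C | intermediate
4 | (2E)-but-2-ene-1,4-diol | OC/C=C/CO | starting material
5 | (2E)-4-[(4-methoxyphenyl)methoxy]but-2-en-1-ol | OC/C=C/COCc1ccc(OC)cc1 | intermediate
6 | [(2S,3S)-3-{[(4-methoxyphenyl)methoxy]methyl}oxiran-2-yl]methanol | OC[C@@H]1O[C@H]1COCc1ccc(OC)cc1 | intermediate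
7 | bromo{3-[(tert-butyldiphenylsilyl)oxy]prop-1-en-2-yl}magnesium (not isolated) | C=C([Mg]Br)CO[Si](c1ccccc1)(c1ccccc1)C(C)(C)C | intermediate
8 | (2R,3R)-2-{3-[(tert-butyldiphenylsilyl)oxy]prop-1-en-2-yl}-4-[(4-methoxyphenyl)methoxy]butane-1,3-diol | OC[C@@H](C(=C)CO[Si](c1ccccc1)(c1ccccc1)C(C)(C)C)[C@@H](O)COCc1ccc(OC)cc1 | intermediate
9 | (2R,3R)-4-[(tert-butyldimethylsilyl)oxy]-3-{3-[(tert-butyldiphenylsilyl)oxy]prop-1-en-2-yl}-1-[(4-methoxyphenyl)methoxy]butan-2-ol | CC(C)(C)[Si](C)(C)OC[C@@H](C(=C)CO[Si](c1ccccc1)(c1ccccc1)C(C)(C)C)[C@@H](O)COCc1ccc(OC)cc1 | intermediate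
10 | (4R)-4-[(2R)-1-[(tert-butyldimethylsilyl)oxy]-3-{[(tert-butyldiphenylsilyl)oxy]methyl}but-3-en-2-yl]-2-(4-methoxyphenyl)-1,3-dioxolane (both acetal epimers) | CC(C)(C)[Si](C)(C)OC[C@@H](C(=C)CO[Si](c1ccccc1)(c1ccccc1)C(C)(C)C)[C@@H]1COC(c2ccc(OC)cc2)O1 | intermediate
11 | (2R,3R)-4-[(tert-butyldimethylsilyl)oxy]-3-{3-[(tert-butyldiphenylsilyl)oxy]prop-1-en-2-yl}-2-[(4-methoxyphenyl)methoxy]butan-1-ol | CC(C)(C)[Si](C)(C)OC[C@@H](C(=C)CO[Si](c1ccccc1)(c1ccccc1)C(C)(C)C)[C@@H](OCc1ccc(OC)cc1)CO | intermediate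
12 | (2R,3R)-4-[(tert-butyldimethylsilyl)oxy]-3-{3-[(tert-butyldiphenylsilyl)oxy]prop-1-en-2-yl}-2-[(4-methoxyphenyl)methoxy]butanal (east fragment) | CC(C)(C)[Si](C)(C)OC[C@@H](C(=C)CO[Si](c1ccccc1)(c1ccccc1)C(C)(C)C)[C@@H](OCc1ccc(OC)cc1)C=O | intermediate
13 | pent-4-yn-1-ol | C#CCCCO | starting material
14 | dimethylaluminium (4E)-5-(dimethylalumanyl)-4-methylpent-4-en-1-olate (not isolated) | C[Al](C)/C=C(\C)CCCO[Al](C)C | intermediate
15 | (4E)-5-iodo-4-methylpent-4-en-1-ol | I/C=C(\C)CCCO | intermediate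
16 | (4E)-4-methyl-5-(tributylstannyl)pent-4-en-1-ol | CCCC[Sn](CCCC)(CCCC)/C=C(\C)CCCO | intermediate
17 | (4E)-4-methyl-5-(tributylstannyl)pent-4-enal | CCCC[Sn](CCCC)(CCCC)/C=C(\C)CCC=O | intermediate
18 | iodoethane | CCI | starting material
19 | ethyl(triphenyl)phosphonium iodide | CC[P+](c1ccccc1)(c1ccccc1)c1ccccc1.[I-] | intermediate
20 | ethylidene(triphenyl)phosphorane (not isolated) | CC=P(c1ccccc1)(c1ccccc1)c1ccccc1 | intermediate
21 | (1-iodoethyl)(triphenyl)phosphonium iodide (not isolated) | CC(I)[P+](c1ccccc1)(c1ccccc1)c1ccccc1.[I-] | intermediate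
22 | (1-iodoethylidene)(triphenyl)phosphorane (not isolated) | CC(I)=P(c1ccccc1)(c1ccccc1)c1ccccc1 | intermediate
23 | tributyl[(1E,5Z)-6-iodo-2-methylhepta-1,5-dien-1-yl]stannane (west fragment) | CCCC[Sn](CCCC)(CCCC)/C=C(\C)CC/C=C(/C)I | intermediate
24 | [(2E,6E)-6-methyl-7-(tributylstannyl)hepta-2,6-dien-2-yl]lithium, lithium in the place of iodine (not isolated) | CCCC[Sn](CCCC)(CCCC)/C=C(\C)CC/C=C(/C)[Li] | intermediate
25 | bromo[(2Z,6E)-6-methyl-7-(tributylstannyl)hepta-2,6-dien-2-yl]magnesium (not isolated) | CCCC[Sn](CCCC)(CCCC)/C=C(\C)CC/C=C(/C)[Mg]Br | intermediate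
26 | bromomagnesium (2R,3R,4R,5Z,9E)-1-[(tert-butyldimethylsilyl)oxy]-2-{3-[(tert-butyldiphenylsilyl)oxy]prop-1-en-2-yl}-3-[(4-methoxyphenyl)methoxy]-5,9-dimethyl-10-(tributylstannyl)deca-5,9-dien-4-olate (not isolated) | CCCC[Sn](CCCC)(CCCC)/C=C(\C)CC/C=C(/C)[C@@H](O[Mg]Br)[C@H](OCc1ccc(OC)cc1)[C@H](C(=C)CO[Si](c1ccccc1)(c1ccccc1)C(C)(C)C)CO[Si](C)(C)C(C)(C)C | intermediate
27 | (2R,3R,4R,5Z,9E)-1-[(tert-butyldimethylsilyl)oxy]-2-{3-[(tert-butyldiphenylsilyl)oxy]prop-1-en-2-yl}-3-[(4-methoxyphenyl)methoxy]-5,9-dimethyl-10-(tributylstannyl)deca-5,9-dien-4-yl acetate | CCCC[Sn](CCCC)(CCCC)/C=C(\C)CC/C=C(/C)[C@@H](OC(C)=O)[C@H](OCc1ccc(OC)cc1)[C@H](C(=C)CO[Si](c1ccccc1)(c1ccccc1)C(C)(C)C)CO[Si](C)(C)C(C)(C)C | intermediate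
28 | (2R,3R,4R,5Z,9E)-1-[(tert-butyldimethylsilyl)oxy]-2-{3-[(tert-butyldiphenylsilyl)oxy]prop-1-en-2-yl}-10-iodo-3-[(4-methoxyphenyl)methoxy]-5,9-dimethyldeca-5,9-dien-4-yl acetate | I/C=C(\C)CC/C=C(/C)[C@@H](OC(C)=O)[C@H](OCc1ccc(OC)cc1)[C@H](C(=C)CO[Si](c1ccccc1)(c1ccccc1)C(C)(C)C)CO[Si](C)(C)C(C)(C)C | intermediate
29 | (2R,3R,4R,5Z,9E)-2-{3-[(tert-butyldiphenylsilyl)oxy]prop-1-en-2-yl}-1-hydroxy-10-iodo-3-[(4-methoxyphenyl)methoxy]-5,9-dimethyldeca-5,9-dien-4-yl acetate | I/C=C(\C)CC/C=C(/C)[C@@H](OC(C)=O)[C@H](OCc1ccc(OC)cc1)[C@H](C(=C)CO[Si](c1ccccc1)(c1ccccc1)C(C)(C)C)CO | intermediate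
30 | (2S,3R,4R,5Z,9E)-2-{3-[(tert-butyldiphenylsilyl)oxy]prop-1-en-2-yl}-10-iodo-3-[(4-methoxyphenyl)methoxy]-5,9-dimethyl-1-oxodeca-5,9-dien-4-yl acetate | I/C=C(\C)CC/C=C(/C)[C@@H](OC(C)=O)[C@H](OCc1ccc(OC)cc1)[C@H](C(=C)CO[Si](c1ccccc1)(c1ccccc1)C(C)(C)C)C=O | intermediate
31 | alkenylchromium dichloride of 30, CrCl2 in the place of iodine, (E) geometry kept (not isolated) | Cl[Cr](Cl)/C=C(\C)CC/C=C(/C)[C@@H](OC(C)=O)[C@H](OCc1ccc(OC)cc1)[C@H](C(=C)CO[Si](c1ccccc1)(c1ccccc1)C(C)(C)C)C=O | intermediate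
32 | (6S,7R,8R,9R)-9-acetoxy-12-[(tert-butyldiphenylsilyl)oxy]-8-[(4-methoxybenzyl)oxy]germacra-1(10)Z,4E,11(13)-trien-6-ol | O[C@H]1/C=C(\C)CC/C=C(/C)[C@@H](OC(C)=O)[C@H](OCc2ccc(OC)cc2)[C@@H]1C(=C)CO[Si](c1ccccc1)(c1ccccc1)C(C)(C)C | intermediate
33 | (6S,7R,8R,9R)-9-acetoxy-8-[(4-methoxybenzyl)oxy]germacra-1(10)Z,4E,11(13)-triene-6,12-diol | O[C@H]1/C=C(\C)CC/C=C(/C)[C@@H](OC(C)=O)[C@H](OCc2ccc(OC)cc2)[C@@H]1C(=C)CO | intermediate
34 | (6S,7R,8R,9R)-9-acetoxy-6-hydroxy-8-[(4-methoxybenzyl)oxy]germacra-1(10)Z,4E,11(13)-trien-12-al (not isolated) | O[C@H]1/C=C(\C)CC/C=C(/C)[C@@H](OC(C)=O)[C@H](OCc2ccc(OC)cc2)[C@@H]1C(=C)C=O | intermediate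
35 | (6S,7R,8R,9R)-9-acetoxy-6,12-epoxy-8-[(4-methoxybenzyl)oxy]germacra-1(10)Z,4E,11(13)-trien-12-ol, lactol, both C12 epimers (not isolated) | C=C1C(O)O[C@H]2/C=C(\C)CC/C=C(/C)[C@@H](OC(C)=O)[C@H](OCc3ccc(OC)cc3)[C@H]12 | intermediate
36 | (6S,7R,8R,9R)-9-acetoxy-8-[(4-methoxybenzyl)oxy]germacra-1(10)Z,4E,11(13)-trien-12,6-olide | C=C1C(=O)O[C@H]2/C=C(\C)CC/C=C(/C)[C@@H](OC(C)=O)[C@H](OCc3ccc(OC)cc3)[C@H]12 | intermediate
37 | (6S,7S,8R,9R)-9-acetoxy-8-hydroxygermacra-1(10)Z,4E,11(13)-trien-12,6-olide | C=C1C(=O)O[C@H]2/C=C(\C)CC/C=C(/C)[C@@H](OC(C)=O)[C@H](O)[C@H]12 | intermediate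
38 | methyl (2Z)-2-methylbut-2-enoate (methyl angelate) | C/C=C(/C)C(=O)OC | starting material
39 | (2Z)-2-methylbut-2-en-1-ol | C/C=C(/C)CO | intermediate
40 | [(2S,3R)-2,3-dimethyloxiran-2-yl]methanol | OC[C@]1(C)O[C@@H]1C | intermediate
41 | (2R,3R)-2,3-dimethyloxirane-2-carboxylic acid | OC(=O)[C@]1(C)O[C@@H]1C | intermediate
42 | (2R,3R)-2,3-dimethyloxirane-2-carboxylic 2,4,6-trichlorobenzoic anhydride (not isolated) | O=C(OC(=O)[C@]1(C)O[C@@H]1C)c1c(Cl)cc(Cl)cc1Cl | intermediate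
43 | (3aR,4R,5R,6Z,10E,11aS)-5-(acetyloxy)-6,10-dimethyl-3-methylidene-2-oxo-2,3,3a,4,5,8,9,11a-octahydrocyclodeca[b]furan-4-yl (2R,3R)-2,3-dimethyloxirane-2-carboxylate (CNP0304643.4) | C=C1C(=O)O[C@H]2/C=C(\C)CC/C=C(/C)[C@@H](OC(C)=O)[C@H](OC(=O)[C@]3(C)O[C@@H]3C)[C@H]12 | target

**Step count and risks**

Total step count: 26.
Longest linear sequence: 16 steps (4 → 5 → 6 → 8 → 9 → 10 → 11 → 12 → 27 → 28 → 29 → 30 → 32 → 33 → 36 → 37 → 43, that is steps 3–9, 15–22 and 26; the line from 1 through steps 1, 2, 5–9, 15–22, 26 is equally long).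

The three steps most likely to fail:

Step 5 (site of epoxide opening). Attack at C3 instead of C2 would give a 1,2-diol; NaIO4 would remove it, but at a cost in yield. The fallback sets out from 6 and comes back at 8. Oxidation of 6 with TEMPO/PhI(OAc)2 in MeCN/H2O gives (2R,3S)-3-{[(4-methoxyphenyl)methoxy]methyl}oxirane-2-carboxylic acid F1. Its carboxylate is then opened with 7 and catalytic CuI; in a glycidic acid the carbon α to the carboxylate is the electronically preferred site of SN2 attack, so the same inversion at the future C7 results. This gives (2S,3R)-2-{3-[(tert-butyldiphenylsilyl)oxy]prop-1-en-2-yl}-3-hydroxy-4-[(4-methoxyphenyl)methoxy]butanoic acid F2, and LiAlH4 in THF at 0 °C reduces the carboxyl group to the primary alcohol, which is 8.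

Step 15 (facial selectivity of the fragment union; the acetate is made before the epimers can be separated as alcohols). The fallback sets out from 23 and 12 and comes back at 27. Alkenyllithium 24 is added to 12 in THF at −78 °C without magnesium salt or acetylation, and the product is isolated as (2R,3R,5Z,9E)-1-[(tert-butyldimethylsilyl)oxy]-2-{3-[(tert-butyldiphenylsilyl)oxy]prop-1-en-2-yl}-3-[(4-methoxyphenyl)methoxy]-5,9-dimethyl-10-(tributylstannyl)deca-5,9-dien-4-ol F3, as both C4 epimers. Dess–Martin oxidation converges them to (2R,3R,5Z,9E)-1-[(tert-butyldimethylsilyl)oxy]-2-{3-[(tert-butyldiphenylsilyl)oxy]prop-1-en-2-yl}-3-[(4-methoxyphenyl)methoxy]-5,9-dimethyl-10-(tributylstannyl)deca-5,9-dien-4-one F4. Reagent-controlled reduction with (R)-2-methyl-CBS-oxazaborolidine and catecholborane (alkenyl group as the large substituent) gives (2R,3R,4R,5Z,9E)-1-[(tert-butyldimethylsilyl)oxy]-2-{3-[(tert-butyldiphenylsilyl)oxy]prop-1-en-2-yl}-3-[(4-methoxyphenyl)methoxy]-5,9-dimethyl-10-(tributylstannyl)deca-5,9-dien-4-ol F5. Ac2O, DMAP and pyridine then give 27.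

Step 19 (ten-membered ring closure). Oligomerisation competes, and the two branches on C7 are of similar size, so the Felkin–Anh preference for 6S may be weak or reversed in the cyclic transition state. The fallback sets out from 30 and comes back at 32. If the closure gives mainly (6R,7R,8R,9R)-9-acetoxy-12-[(tert-butyldiphenylsilyl)oxy]-8-[(4-methoxybenzyl)oxy]germacra-1(10)Z,4E,11(13)-trien-6-ol F6, it is oxidised with Dess–Martin periodinane to (7S,8R,9R)-9-acetoxy-12-[(tert-butyldiphenylsilyl)oxy]-8-[(4-methoxybenzyl)oxy]germacra-1(10)Z,4E,11(13)-trien-6-one F7. The ring enone is then reduced with (S)-2-methyl-CBS-oxazaborolidine and catecholborane at −78 °C, so that C6 is set by the reagent and not by the C–C bond formation, giving 32.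

Further compounds
F1 | step 5 | (2R,3S)-3-{[(4-methoxyphenyl)methoxy]methyl}oxirane-2-carboxylic acid | OC(=O)[C@@H]1O[C@H]1COCc1ccc(OC)cc1
F2 | step 5 | (2S,3R)-2-{3-[(tert-butyldiphenylsilyl)oxy]prop-1-en-2-yl}-3-hydroxy-4-[(4-methoxyphenyl)methoxy]butanoic acid | OC(=O)[C@@H](C(=C)CO[Si](c1ccccc1)(c1ccccc1)C(C)(C)C)[C@@H](O)COCc1ccc(OC)cc1
F3 | step 15 | (2R,3R,5Z,9E)-1-[(tert-butyldimethylsilyl)oxy]-2-{3-[(tert-butyldiphenylsilyl)oxy]prop-1-en-2-yl}-3-[(4-methoxyphenyl)methoxy]-5,9-dimethyl-10-(tributylstannyl)deca-5,9-dien-4-ol (both C4 epimers) | CCCC[Sn](CCCC)(CCCC)/C=C(\C)CC/C=C(/C)C(O)[C@H](OCc1ccc(OC)cc1)[C@H](C(=C)CO[Si](c1ccccc1)(c1ccccc1)C(C)(C)C)CO[Si](C)(C)C(C)(C)C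
F4 | step 15 | (2R,3R,5Z,9E)-1-[(tert-butyldimethylsilyl)oxy]-2-{3-[(tert-butyldiphenylsilyl)oxy]prop-1-en-2-yl}-3-[(4-methoxyphenyl)methoxy]-5,9-dimethyl-10-(tributylstannyl)deca-5,9-dien-4-one | CCCC[Sn](CCCC)(CCCC)/C=C(\C)CC/C=C(/C)C(=O)[C@H](OCc1ccc(OC)cc1)[C@H](C(=C)CO[Si](c1ccccc1)(c1ccccc1)C(C)(C)C)CO[Si](C)(C)C(C)(C)C
F5 | step 15 | (2R,3R,4R,5Z,9E)-1-[(tert-butyldimethylsilyl)oxy]-2-{3-[(tert-butyldiphenylsilyl)oxy]prop-1-en-2-yl}-3-[(4-methoxyphenyl)methoxy]-5,9-dimethyl-10-(tributylstannyl)deca-5,9-dien-4-ol | CCCC[Sn](CCCC)(CCCC)/C=C(\C)CC/C=C(/C)[C@@H](O)[C@H](OCc1ccc(OC)cc1)[C@H](C(=C)CO[Si](c1ccccc1)(c1ccccc1)C(C)(C)C)CO[Si](C)(C)C(C)(C)C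
F6 | step 19 | (6R,7R,8R,9R)-9-acetoxy-12-[(tert-butyldiphenylsilyl)oxy]-8-[(4-methoxybenzyl)oxy]germacra-1(10)Z,4E,11(13)-trien-6-ol | O[C@@H]1/C=C(\C)CC/C=C(/C)[C@@H](OC(C)=O)[C@H](OCc2ccc(OC)cc2)[C@@H]1C(=C)CO[Si](c1ccccc1)(c1ccccc1)C(C)(C)C
F7 | step 19 | (7S,8R,9R)-9-acetoxy-12-[(tert-butyldiphenylsilyl)oxy]-8-[(4-methoxybenzyl)oxy]germacra-1(10)Z,4E,11(13)-trien-6-one | O=C1/C=C(\C)CC/C=C(/C)[C@@H](OC(C)=O)[C@H](OCc2ccc(OC)cc2)[C@@H]1C(=C)CO[Si](c1ccccc1)(c1ccccc1)C(C)(C)C
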